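**Plan**
- Feature: the side-chain ring C3(=O)–O–C4(CH3)2–C5(=C6)–C1=C2 is a 4-alkylidene-5,5-dimethylcyclopent-2-enone with one oxygen between carbonyl C3 and the tertiary carbon C4, so the last retrosynthetic cut removes that ring oxygen (C3–O and O–C4).
- Further cuts: C6–C7 (aldehyde plus alkenyl iodide), C14–C15 and C15–O (glycidate, tethered through the C17 oxygen), C13–C17 (aldol), C8–C7 and C8–CH3 (enolate alkylations). This leads back to (S)-carvone, 3-furaldehyde and 2,2-dimethylcyclopentane-1,3-dione.
- Forward: the carvone ring is kept as the cyclohexane. C8 is made quaternary, the furyl carbinol is added at C13, a tethered Darzens reaction closes an epoxy-δ-lactone that is opened to the methyl glycidate and oxidised at C17, and the isopropenyl group is cut down to the carbinol. The cyclopentenone is then attached at C7 and the lactone ring is closed last by oxygen insertion.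
- Stereochemistry: C9 comes from (S)-carvone; C8 from alkylation anti to the isopropenyl group; C13 from axial aldol attack cis to it; C14 and C15 from the tether; the carbinol from Felkin–Anh reduction; the C5=C6 geometry from a stereoselective boron–Wittig olefination carried on with retention.

Key step: step 19

Locants used below: cyclohexane carbons C14 (spiro-epoxide carbon, former carvone C1), C13, C12, C11, C9 (former carvone C5), C8; C15/C16 glycidate CH and ester carbon; C17 furyl-bearing carbon; C10 carbinol carbon; C7 ketone carbon on C8; C6–C1 side-chain ring as in the first plan line.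

Step 1
Reactants: 1 (S)-(+)-carvone
Product: 3 (5S,6R)-6-methylcarvone (trans isomer; minor C8 epimer carried along), via lithium dienolate 2 (not isolated)
Conditions: LiN(i-Pr)2, THF, −78 °C; MeI, −78 to 0 °C
Reagents that add atoms: iodomethane, CI
Why: Kinetic α′-deprotonation of the enone gives the cross-conjugated dienolate and its SN2 methylation (enolate alkylation) occurs mainly anti to the neighbouring isopropenyl group, although the C8 configuration is irrelevant here because this centre is re-enolised in step 2.

Step 2
Reactants: 3 (5S,6R)-6-methylcarvone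
Product: 5 (5R,6S)-6-[(4-methoxybenzyloxy)methyl]-6-methylcarvone (CH2OPMB trans to isopropenyl), via lithium enolate 4 (not isolated)
Conditions: LiN(i-Pr)2, THF, −78 to −40 °C; PMBOCH2Cl, −78 to −20 °C
Reagents that add atoms: 4-methoxybenzyl chloromethyl ether, COc1ccc(COCCl)cc1
Why: Enolate alkylation of the tetrasubstituted α′-enolate with the reactive α-chloro ether creates the C8 quaternary centre, the electrophile entering on the face opposite the adjacent C9 isopropenyl group so that CH2OPMB ends trans and methyl cis to it, and a lithium enolate in THF without polar additives should react at carbon and not at oxygen.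

Step 3
Reactants: 5 (5R,6S)-6-[(4-methoxybenzyloxy)methyl]-6-methylcarvone; 6 3-furaldehyde
Product: 8 C13 aldol (2S,5R,6S)-2-[(S)-furan-3-yl(hydroxy)methyl]-6-[(4-methoxybenzyloxy)methyl]-2,6-dimethyl-5-(prop-1-en-2-yl)cyclohexan-1-one, via lithium enolate 7 (not isolated)
Conditions: LiBH(s-Bu)3, THF, −78 °C; then 6, −78 °C; aq NH4Cl at −78 °C
Reagents that add atoms: none
Why: 1,4-Hydride delivery gives the C13=C14 enolate regiospecifically and its aldol addition to 6 (reductive aldol) should take place by axial attack on the half-chair with equatorial isopropenyl, syn only to the small C8 methyl and anti to CH2OPMB, which places C17 cis to the C9 substituent, while the Zimmerman–Traxler chair of the ring enolate sets the C17 carbinol (hydroxyl syn to the C13 methyl), a centre that is removed in step 7.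

Step 4
Reactants: 8 C13 aldol
Product: 9 C17 chloroacetate of 8
Conditions: (ClCH2CO)2O, pyridine, DMAP (cat.), CH2Cl2, 0 °C
Reagents that add atoms: chloroacetic anhydride, O=C(CCl)OC(=O)CCl
Why: DMAP-catalysed acylation of the neopentylic alcohol with the anhydride installs the α-chloroacetate tether under conditions too mild for retro-aldol cleavage and creates no stereocentre.

Step 5
Reactants: 9 C17 chloroacetate
Product: 11 epoxy lactone (14,15-epoxide fused to the C16–O–C17 δ-lactone; epoxide oxygen cis to C17), via potassium chloro-alkoxide 10 (not isolated)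
Conditions: KN(SiMe3)2, THF, −78 to 0 °C
Reagents that add atoms: none
Why: In this intramolecular Darzens condensation the chloroacetate enolate adds to the doubly neopentylic C14 ketone through a six-membered chair in which the C17 tether is equatorial, giving the trans-fused aldolate with C15 on the face opposite C17 (the cis-fused alternatives would put the tether or C15 syn-axial to the C8 methyl or to the C9 substituent), and the axial alkoxide then displaces chloride with inversion, the lactone ring forcing C16 cis to C13 on the epoxide.

Step 6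
Reactants: 11 epoxy lactone
Product: 13 methyl 14,15-epoxy-17-hydroxy ester (methyl glycidate with free furyl carbinol), via lithium carboxylate 12 (not isolated)
Conditions: LiOH·H2O, THF/H2O, 0 °C to rt; evaporate; MeI, DMF, rt
Reagents that add atoms: lithium hydroxide, [Li+].[OH-]; iodomethane, CI
Why: Hydroxide opens the δ-lactone irreversibly as the carboxylate (saponification) and SN2 methylation of that carboxylate in DMF gives the methyl ester without any acidic stage at which the hydroxy acid could relactonise, so that no stereocentre is touched.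

Step 7
Reactants: 13 methyl 14,15-epoxy-17-hydroxy ester
Product: 14 17-ketone (3-furoyl) methyl glycidate
Conditions: Dess–Martin periodinane, pyridine, CH2Cl2, 0 °C to rt
Reagents that add atoms: none
Why: Dess–Martin oxidation converts the hindered furyl carbinol into the 3-furoyl ketone, which erases the C17 centre and rules out relactonisation, while the pyridine buffer protects the epoxide.

Step 8
Reactants: 14 17-ketone methyl glycidate
Product: 15 C10 methyl ketone
Conditions: OsO4 (cat.), NaIO4, 2,6-lutidine, dioxane/H2O, rt
Reagents that add atoms: sodium periodate, [Na+].[O-]I(=O)(=O)=O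
Why: Lemieux–Johnson cleavage (osmylation then periodate glycol cleavage) is selective for the electron-rich 1,1-disubstituted alkene because the furan is now deactivated by its acyl group and no other alkene is present.

Step 9
Reactants: 15 C10 methyl ketone
Product: 16 (10R)-alcohol
Conditions: LiBH(s-Bu)3, THF, −78 °C; aq NH4Cl
Reagents that add atoms: none
Why: Felkin–Anh reduction of the methyl ketone by the bulky trialkylborohydride, with quaternary C8 as the large group anti to the incoming hydride and the hydride passing the C9 hydrogen, should give the (10R)-carbinol, whereas the aryl ketone on quaternary C13 and the ester are too hindered or too unreactive at −78 °C.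

Step 10
Reactants: 16 (10R)-alcohol
Product: 17 C10 triethylsilyl ether
Conditions: Et3SiCl, imidazole, DMAP (cat.), DMF, rt
Reagents that add atoms: chlorotriethylsilane, CC[Si](Cl)(CC)CC
Why: Silylation of the secondary alcohol under standard silyl chloride/imidazole conditions masks the hydroxyl that would otherwise form a lactol with the C7 aldehyde made in step 12.

Step 11
Reactants: 17 C10 triethylsilyl ether
Product: 18 C7 primary alcohol
Conditions: DDQ, CH2Cl2/pH 7 phosphate buffer, 0 °C
Reagents that add atoms: none
Why: DDQ removes the 4-methoxybenzyl group by benzylic oxidation to the oxocarbenium ion and hydrolysis (oxidative ether cleavage), conditions that leave the silyl ether, the epoxide, the ester and the deactivated furan untouched.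

Step 12
Reactants: 18 C7 primary alcohol
Product: 19 C7 aldehyde
Conditions: Dess–Martin periodinane, pyridine, CH2Cl2, rt
Reagents that add atoms: none
Why: Dess–Martin oxidation of the neopentyl primary alcohol gives a non-enolisable aldehyde that cannot epimerise or eliminate.

Step 13
Reactants: 20 2,2-dimethylcyclopentane-1,3-dione
Product: 21 (E)-2,2-dimethyl-3-[(4,4,5,5-tetramethyl-1,3,2-dioxaborolan-2-yl)methylidene]cyclopentan-1-one
Conditions: CH2(Bpin)2, lithium 2,2,6,6-tetramethylpiperidide, THF, 0 °C; then 20, −78 °C to rt; aq NH4Cl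
Reagents that add atoms: bis(4,4,5,5-tetramethyl-1,3,2-dioxaborolan-2-yl)methane, CC1(C)OB(CB2OC(C)(C)C(C)(C)O2)OC1(C)C
Why: In this boron–Wittig olefination the α-boryl carbanion adds to one of the two equivalent carbonyl groups and syn-elimination of the boron-bound oxygen gives the trisubstituted alkenyl boronate with boron anti to the quaternary α-carbon, which is the (E)-geometry later needed at C5=C6.

Step 14
Reactants: 21 (E)-alkenyl pinacol boronate
Product: 22 (E)-3-(iodomethylidene)-2,2-dimethylcyclopentan-1-one
Conditions: NaI, TsN(Cl)Na (chloramine-T), THF/H2O, rt, dark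
Reagents that add atoms: sodium iodide, [Na+].[I-]
Why: Ipso-iododeboronation by electrophilic iodine generated from iodide and chloramine-T proceeds with retention of alkene geometry, and the near-neutral medium avoids base-mediated α-iodination of the ketone.

Step 15
Reactants: 22 (E)-3-(iodomethylidene)-2,2-dimethylcyclopentan-1-one
Product: 24 (E)-4-(iodomethylidene)-5,5-dimethylcyclopent-2-en-1-one, via lithium enolate 23 (not isolated)
Conditions: LiN(i-Pr)2, THF, −78 °C; PhS(Cl)=N-t-Bu, −78 °C
Reagents that add atoms: none
Why: In this Mukaiyama dehydrogenation the only possible enolate is captured at sulfur by the sulfinimidoyl chloride and the α-sulfilimine undergoes syn-elimination at low temperature towards the allylic C1 hydrogen, giving the conjugated dienone without touching the alkenyl iodide.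

Step 16
Reactants: 19 C7 aldehyde; 24 (E)-4-(iodomethylidene)-5,5-dimethylcyclopent-2-en-1-one
Product: 26 C7 allylic alcohol (both C7 epimers), via alkenylchromium dichloride 25 (not isolated)
Conditions: CrCl2, NiCl2 (cat.), DMSO, rt
Reagents that add atoms: none
Why: Nozaki–Hiyama–Kishi coupling, in which nickel-catalysed formation of the alkenyl species of trivalent chromium occurs with retention of geometry and this reagent adds only to the aldehyde among the carbonyl groups present, forms the C6–C7 bond, the new C7 carbinol centre being of no consequence because it is oxidised in step 17.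

Step 17
Reactants: 26 C7 allylic alcohol
Product: 27 dienedione C10 triethylsilyl ether
Conditions: Dess–Martin periodinane, pyridine, CH2Cl2, 0 °C
Reagents that add atoms: none
Why: Dess–Martin oxidation of the allylic alcohol gives the cross-conjugated dienedione and removes the C7 centre, with the acyl group remaining on the side of C5 remote from the gem-dimethyl carbon, which is also the thermodynamically preferred geometry.

Step 18
Reactants: 27 dienedione C10 triethylsilyl ether
Product: 28 cyclopentenone analogue of the target (free C10 alcohol)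
Conditions: HF·pyridine, pyridine, THF, 0 °C
Reagents that add atoms: none
Why: Fluoride-mediated desilylation of the triethylsilyl ether under pyridine-buffered conditions liberates the C10 alcohol without opening the epoxide or adding to the dienedione.

Step 19
Reactants: 28 cyclopentenone analogue of the target
Product: 30 CNP0293135.1, via Criegee adduct 29 (not isolated)
Conditions: mCPBA, CH2Cl2, 0 °C to rt
Reagents that add atoms: 3-chloroperoxybenzoic acid, OOC(=O)c1cccc(Cl)c1
Why: The peracid adds to the C3 carbonyl to give the Criegee adduct 29, and the C3–C4 bond migrates to the proximal peroxide oxygen with loss of 3-chlorobenzoate, so that oxygen is inserted between C3 and C4 (Baeyer–Villiger oxidation). The closest known reaction type is the peracid ring expansion of 5,5-disubstituted cyclopent-2-enones to 6,6-disubstituted 5,6-dihydro-2H-pyran-2-ones. The six-membered lactone arises by ring expansion through this 1,2-shift and not by an end-to-end cyclisation. No stereocentre is formed and the migrating carbon is achiral. The step needs attack at C3 in preference to the C7 and C17 ketones and migration of C4 in preference to vinylic C2; C3 is flanked only by the gem-dimethyl carbon whereas C7 and C17 sit on the quaternary ring carbons C8 and C13 beside the spiro-epoxide, and a tertiary allylic carbon migrates far better than an sp2 carbon. All C=C bonds are conjugated to carbonyl groups and the furan carries an acyl group, which should slow epoxidation and furan oxidation.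

**Compound list**
1 | (S)-(+)-carvone | O=C1C(C)=CC[C@H](C(C)=C)C1 | starting material
2 | lithium dienolate of 1 (not isolated) | [Li+].[O-]C1=C[C@@H](C(C)=C)CC=C1C | intermediate
3 | (5S,6R)-6-methylcarvone (trans; minor C8 epimer carried along) | O=C1C(C)=CC[C@H](C(C)=C)[C@H]1C | intermediate
4 | lithium enolate of 3 (not isolated) | [Li+].[O-]C1=C(C)[C@@H](C(C)=C)CC=C1C | intermediate
5 | (5R,6S)-6-[(4-methoxybenzyloxy)methyl]-6-methylcarvone | O=C1C(C)=CC[C@H](C(C)=C)[C@@]1(C)COCc1ccc(OC)cc1 | intermediate
6 | 3-furaldehyde | O=Cc1ccoc1 | starting material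
7 | lithium C13=C14 enolate from conjugate reduction of 5 (not isolated) | [Li+].[O-]C1=C(C)CC[C@H](C(C)=C)[C@@]1(C)COCc1ccc(OC)cc1 | intermediate
8 | C13 aldol, (2S,5R,6S)-2-[(S)-furan-3-yl(hydroxy)methyl]-6-[(4-methoxybenzyloxy)methyl]-2,6-dimethyl-5-(prop-1-en-2-yl)cyclohexan-1-one | O=C1[C@](C)([C@@H](O)c2ccoc2)CC[C@H](C(C)=C)[C@@]1(C)COCc1ccc(OC)cc1 | intermediate
9 | C17 chloroacetate of 8 | O=C1[C@](C)([C@@H](OC(=O)CCl)c2ccoc2)CC[C@H](C(C)=C)[C@@]1(C)COCc1ccc(OC)cc1 | intermediate
10 | potassium C14 alkoxide of the 15-chloro δ-lactone (not isolated) | [K+].[O-][C@@]12[C@](C)([C@H](c3ccoc3)OC(=O)[C@@H]1Cl)CC[C@H](C(C)=C)[C@@]2(C)COCc4ccc(OC)cc4 | intermediate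
11 | epoxy lactone (14,15-epoxide fused to the C16–O–C17 δ-lactone, epoxide oxygen cis to C17 and to the C8 methyl) | O=C1[C@H]2O[C@@]23[C@](C)([C@H](c4ccoc4)O1)CC[C@H](C(C)=C)[C@@]3(C)COCc5ccc(OC)cc5 | intermediate
12 | lithium 14,15-epoxy-17-hydroxy carboxylate (not isolated) | [Li+].[O-]C(=O)[C@H]1O[C@@]12[C@](C)([C@@H](O)c3ccoc3)CC[C@H](C(C)=C)[C@@]2(C)COCc4ccc(OC)cc4 | intermediate
13 | methyl 14,15-epoxy-17-hydroxy ester | COC(=O)[C@H]1O[C@@]12[C@](C)([C@@H](O)c3ccoc3)CC[C@H](C(C)=C)[C@@]2(C)COCc4ccc(OC)cc4 | intermediate
14 | 17-ketone (3-furoyl) methyl glycidate | COC(=O)[C@H]1O[C@@]12[C@](C)(C(=O)c3ccoc3)CC[C@H](C(C)=C)[C@@]2(C)COCc4ccc(OC)cc4 | intermediate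
15 | C10 methyl ketone | COC(=O)[C@H]1O[C@@]12[C@](C)(C(=O)c3ccoc3)CC[C@H](C(C)=O)[C@@]2(C)COCc4ccc(OC)cc4 | intermediate
16 | (10R)-alcohol | COC(=O)[C@H]1O[C@@]12[C@](C)(C(=O)c3ccoc3)CC[C@H]([C@@H](C)O)[C@@]2(C)COCc4ccc(OC)cc4 | intermediate
17 | C10 triethylsilyl ether | COC(=O)[C@H]1O[C@@]12[C@](C)(C(=O)c3ccoc3)CC[C@H]([C@@H](C)O[Si](CC)(CC)CC)[C@@]2(C)COCc4ccc(OC)cc4 | intermediate
18 | C7 primary alcohol | COC(=O)[C@H]1O[C@@]12[C@](C)(C(=O)c3ccoc3)CC[C@H]([C@@H](C)O[Si](CC)(CC)CC)[C@@]2(C)CO | intermediate
19 | C7 aldehyde | COC(=O)[C@H]1O[C@@]12[C@](C)(C(=O)c3ccoc3)CC[C@H]([C@@H](C)O[Si](CC)(CC)CC)[C@@]2(C)C=O | intermediate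
20 | 2,2-dimethylcyclopentane-1,3-dione | CC1(C)C(=O)CCC1=O | starting material
21 | (E)-2,2-dimethyl-3-[(4,4,5,5-tetramethyl-1,3,2-dioxaborolan-2-yl)methylidene]cyclopentan-1-one | CC1(C)OB(OC1(C)C)/C=C1\CCC(=O)C1(C)C | intermediate
22 | (E)-3-(iodomethylidene)-2,2-dimethylcyclopentan-1-one | O=C1CC/C(=C\I)C1(C)C | intermediate
23 | lithium enolate of 22 (not isolated) | [Li+].[O-]C1=CC/C(=C\I)C1(C)C | intermediate
24 | (E)-4-(iodomethylidene)-5,5-dimethylcyclopent-2-en-1-one | O=C1C=C/C(=C\I)C1(C)C | intermediate
25 | alkenylchromium dichloride from 24 (not isolated) | Cl[Cr](Cl)/C=C1\C=CC(=O)C1(C)C | intermediate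
26 | C7 allylic alcohol (both C7 epimers) | COC(=O)[C@H]1O[C@@]12[C@](C)(C(=O)c3ccoc3)CC[C@H]([C@@H](C)O[Si](CC)(CC)CC)[C@@]2(C)C(O)/C=C1\C=CC(=O)C1(C)C | intermediate
27 | dienedione C10 triethylsilyl ether | COC(=O)[C@H]1O[C@@]12[C@](C)(C(=O)c3ccoc3)CC[C@H]([C@@H](C)O[Si](CC)(CC)CC)[C@@]2(C)C(=O)/C=C1\C=CC(=O)C1(C)C | intermediate
28 | cyclopentenone analogue of the target | COC(=O)[C@H]1O[C@@]12[C@](C)(C(=O)c1ccoc1)CC[C@H]([C@@H](C)O)[C@@]2(C)C(=O)/C=C1\C=CC(=O)C1(C)C | intermediate
29 | Criegee adduct at C3 (not isolated) | COC(=O)[C@H]1O[C@@]12[C@](C)(C(=O)c1ccoc1)CC[C@H]([C@@H](C)O)[C@@]2(C)C(=O)/C=C1\C=CC(O)(OOC(=O)c2cccc(Cl)c2)C1(C)C | intermediate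
30 | CNP0293135.1 | COC(=O)[C@H]1O[C@@]12[C@](C)(C(=O)c1ccoc1)CC[C@H]([C@@H](C)O)[C@@]2(C)C(=O)/C=C1\C=CC(=O)OC1(C)C | target

**Step count**
Total: 19 steps. Longest linear sequence: 16 steps (steps 1–12 and 16–19); the cyclopentenone fragment takes 3 steps (13–15).

**Steps most likely to fail**

Step 5. The tethered enolate may add to the wrong face of C14 through a cis-fused aldolate, or may not add to the doubly neopentylic ketone at all, so that the epoxide forms with the wrong C14 configuration or not at all. The fallback sets out from 8 and separates ring closure from epoxide formation. Esterification of 8 with diethylphosphonoacetic acid (DCC, DMAP) should give the phosphonoacetate F1. Intramolecular Horner–Wadsworth–Emmons olefination (LiCl, DBU, MeCN) should give the C14=C15 unsaturated δ-lactone F2. Weitz–Scheffer epoxidation (t-BuOOH, DBU) should then deliver oxygen to C14 from the face that carries only the C8 methyl group. The route is rejoined at 11.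

Step 19. The peracid may oxidise the furan, insert oxygen at the C7 or C17 ketone, or epoxidise the dienedione faster than it expands the cyclopentenone. The fallback moves the oxygen insertion to the small fragment, where none of these groups is present. It sets out from 24: Baeyer–Villiger oxidation with mCPBA should give (E)-5-(iodomethylidene)-6,6-dimethyl-5,6-dihydro-2H-pyran-2-one F3. Coupling of F3 with 19 (CrCl2, NiCl2 cat., DMSO) should give the lactone allylic alcohol F4. Dess–Martin oxidation should give the lactone ketone triethylsilyl ether F5, and desilylation with HF·pyridine rejoins the route at 30.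

Step 3. The aldehyde must approach C13 syn to the axial C8 methyl group, so facial selectivity may be poor, and the crowded aldolate may revert by retro-aldol cleavage. The fallback reverses the order of the two quaternary centres and sets out from 1. Reductive aldol of the unhindered carvone enolate (LiBH(s-Bu)3; then 6) should give the carvone aldol F6. Silylation (Et3SiOTf, 2,6-lutidine) should give its triethylsilyl ether F7, and methylation at C8 (LiN(i-Pr)2, MeI) the 8-methyl ketone F8. Alkylation with PMBOCH2Cl, now anti to both the isopropenyl group and the C17 substituent, should give the quaternary ketone F9. Removal of the silyl group with HF·pyridine rejoins the route at 8.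

**Further compounds**
F1 | step 5 | C17 diethylphosphonoacetate of 8 | O=C1[C@](C)([C@@H](OC(=O)CP(=O)(OCC)OCC)c2ccoc2)CC[C@H](C(C)=C)[C@@]1(C)COCc1ccc(OC)cc1
F2 | step 5 | C14=C15 unsaturated δ-lactone | O=C1C=C2[C@](C)([C@H](c3ccoc3)O1)CC[C@H](C(C)=C)[C@@]2(C)COCc4ccc(OC)cc4
F3 | step 19 | (E)-5-(iodomethylidene)-6,6-dimethyl-5,6-dihydro-2H-pyran-2-one | O=C1C=C/C(=C\I)C(C)(C)O1
F4 | step 19 | lactone C7 allylic alcohol, C10 triethylsilyl ether (both C7 epimers) | COC(=O)[C@H]1O[C@@]12[C@](C)(C(=O)c3ccoc3)CC[C@H]([C@@H](C)O[Si](CC)(CC)CC)[C@@]2(C)C(O)/C=C1\C=CC(=O)OC1(C)C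
F5 | step 19 | lactone C7 ketone, C10 triethylsilyl ether | COC(=O)[C@H]1O[C@@]12[C@](C)(C(=O)c3ccoc3)CC[C@H]([C@@H](C)O[Si](CC)(CC)CC)[C@@]2(C)C(=O)/C=C1\C=CC(=O)OC1(C)C
F6 | step 3 | carvone aldol, 2-[(S)-furan-3-yl(hydroxy)methyl]-2-methyl-5-(prop-1-en-2-yl)cyclohexan-1-one with C17 cis to isopropenyl | O=C1[C@](C)([C@@H](O)c2ccoc2)CC[C@H](C(C)=C)C1
F7 | step 3 | C17 triethylsilyl ether of the carvone aldol | O=C1[C@](C)([C@@H](O[Si](CC)(CC)CC)c2ccoc2)CC[C@H](C(C)=C)C1
F8 | step 3 | 8-methyl ketone (C8 epimers) | O=C1[C@](C)([C@@H](O[Si](CC)(CC)CC)c2ccoc2)CC[C@H](C(C)=C)C1C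
F9 | step 3 | C8 quaternary ketone, C17 triethylsilyl ether | O=C1[C@](C)([C@@H](O[Si](CC)(CC)CC)c2ccoc2)CC[C@H](C(C)=C)[C@@]1(C)COCc1ccc(OC)cc1
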